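This stirred vessel at constant volume holds a catalyst that turns starting material and reagent into target, while an impurity costs catalyst. You have three earlier runs and four ways of charging.

in all of them: free catalyst 3.8 mM

| run | starting material | reagent | second substrate | impurity | remark | time |
|---|---|---|---|---|---|---|
| Monday's | 38 mM | 114 mM | 76 mM | 1.8 mM | run made earlier |  |
| Sunday's | 38 mM | 114 mM | 76 mM | 0.90 mM | run made earlier |  |
| Thursday's | 38 mM | 114 mM | 76 mM | 3.6 mM | run made earlier |  |
| south-east | 38 mM (in portions, 3, over 80 min) | 114 mM | 76.0 mM | 1.8 mM | first portion at the start, last at 80 min | 2.0 h |
| north-east | 38 mM (fed, over 80 min) | 114 mM | 76.0 mM | 1.8 mM | all else is in the flask from the start; the feed brings no volume worth counting | 2.0 h |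
| south | 38 mM | 114 mM | 76.0 mM | 1.8 mM | everything together at the start | 2.0 h |
| east | 38 mM | 114 mM (fed, over 80 min) | 76.0 mM | 1.8 mM | all else is in the flask from the start; the feed brings no volume worth counting | 2.0 h |

- Monday's (time / min: target / %, starting material / %): 6.00: 32.6, 69.3; 10.0: 43.8, 56.5; 15.0: 55.1, 48.0; 25.0: 66.4, 32.1; 40.0: 77.5, 21.9; 80.0: 88.6, 11.7
- Sunday's (time / min: target / %, starting material / %): 10.0: 53.4, 45.7; 15.0: 64.1, 34.9; 25.0: 75.9, 24.3; 40.0: 83.1, 16.9; 80.0: 90.6, 9.0; 120: 94.0, 5.9
- Thursday's (time / min: target / %, starting material / %): 10.0: 11.3, 88.8; 15.0: 12.3, 88.2; 25.0: 19.2, 84.7; 40.0: 24.7, 76.2; 80.0: 37.8, 64.7; 120: 47.6, 52.1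

(standard deviation of a reading: 1 percentage point)



* which flask leads in amount of target, in percent of the starting material charged ("all alike" within 1.5 percentage points) (south-east / north-east / south / east / all alike)
* how much target is there at the end, in percent of the starting material charged: south-east
* how much target is there at the end, in percent of the starting material charged: north-east
* how much target is there at the end, in percent of the starting material charged: south
* how much target is there at the end, in percent of the starting material charged: east

Thursday's flask has 3.6 mM of impurity against 3.8 mM of free catalyst and still holds 52.1 % of its starting material at 120 min, so I read the impurity as taking catalyst one for one.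

The three runs began from one charge of starting material and reagent, so they can't show whether the rate falls with the fraction left or with the clock. I bet on the clock: surviving catalyst dies off as time passes, and starting material falls pseudo-first-order against it, with the rate proportional to reagent. Then W, minus the logarithm of the fraction left, can be read from Monday's run:

W at 40.0 min: 1.52; W at 80.0 min: 2.15

gain per unit of ln(time): 0.904

W at 2.0 h: 2.51

This last figure is the catalyst budget, the W that a molecule present from the start meets by the end. A molecule added at time t meets W(end) − W(t).

Now turn the settings one at a time.

South, charged at the start, meets the full budget. Fraction left: 0.0811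

South-east: the portions meet the full budget, then what remains after 40.0 min and after 80.0 min. Mean fraction left: 0.381

North-east: averaging over a steady feed gives exp(W at 80 min − W(end)) divided by one plus the gain. Fraction left: 0.364

East: I count reagent as rising in step with time, so the budget up to 80 min shrinks to the gain itself. Fraction left: 0.281

Target is what isn't left, so I expect south to lead, leaving less than the others.

The forecast names south as leader, with south-east 82.6 %, north-east 84.7 %, south 91.9 % and east 91 %, and its south-east stands higher than the target my reckoning leaves there: “Dosing SM hurts, so south leads, with east close behind.”

The flasks give south 92.0 %, east 73.2 %, north-east 69.2 % and south-east 67.5 %, so south leads.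

    starting material + reagent + free catalyst → free catalyst + target (k = 335 L² mol⁻² min⁻¹)
    second substrate + reagent + free catalyst → free catalyst + second product (k = 7.57 L² mol⁻² min⁻¹)
    2 free catalyst → spent catalyst A (k = 10.1 L mol⁻¹ min⁻¹)
    free catalyst + impurity → spent catalyst B (k = 2520 L mol⁻¹ min⁻¹)

By my reckoning, in south-east the portion added at 80.0 min meets 0.360 of the budget of 2.51. Remove the path by which two free catalyst give spent catalyst A, and the gap between south and south-east shrinks from 24 percentage points to 5.1 points, the largest single effect on it.

A neighbour of south has 1.5 mM of free catalyst, less than its 1.8 mM of impurity, so one for one I count no catalyst to carry the budget of 2.51. That neighbour gives 2.63 % of target, with 0 % of free catalyst standing at 2.00 h.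

(The readings were computed for an exercise; scatter was added.)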